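The cyclohexane (C1 quaternary carbon, C2 side-chain CH, C3 alkylidene carbon, C4, C5, C6 carbinol carbon) is closed last at C5–C6. An acyclic iodo ketone, in which an enantioselective Ireland–Claisen rearrangement has set C1 and C2 and an enol tosylate coupling has fixed the (Z)-tetrasubstituted alkene, undergoes a samarium Barbier cyclisation: the C5 alkylsamarium adds to the C6 methyl ketone, creating ring and tertiary alcohol in one operation. The step exploits the 1,3-relation of C6 to C2 across C1 and the allylic strain of the C3 alkylidene, which holds the C2 chain axial and sends the ketone methyl equatorial, so the hydroxyl forms cis to both oxygenated arms.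

Key step: step 14

Assumption: the (S,S)-diazaborolidine controller of step 7 is taken to select the chair that leads to (2R,3R)-acid 12; if its sense of induction is the opposite one, the (R,R)-reagent is used in the same way.

Abbreviations: TBS = tert-butyldimethylsilyl; Ts = p-tolylsulfonyl; homofarnesyl = (3E,7E)-4,8,12-trimethyltrideca-3,7,11-trien-1-yl. Labels C1–C6 follow the overview; Cα is the exocyclic alkene carbon that carries CH3 and the ester or aldehyde.

Step 1
Reactants: 1 methyl acetoacetate; 2 (2E,6E)-farnesyl bromide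
Product: 3 methyl (6E,10E)-7,11,15-trimethyl-3-oxohexadeca-6,10,14-trienoate
Conditions: NaH, THF, 0 °C; n-BuLi, 0 °C; then 2, 0 °C → rt; aq. NH4Cl
Reagents that add atoms: none
Why: Dianion alkylation of the β-keto ester: the more basic terminal carbanion displaces the primary allylic bromide by SN2 without allylic transposition, so both (E) alkenes are retained.

Step 2
Reactants: 3
Product: 4 methyl (2E,6E,10E)-7,11,15-trimethyl-3-(trifluoromethylsulfonyloxy)hexadeca-2,6,10,14-tetraenoate (triflate trans to the ester)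
Conditions: Tf2O, 25% aq. Me4NOH, toluene, 5 °C
Reagents that add atoms: triflic anhydride, O=S(=O)(OS(=O)(=O)C(F)(F)F)C(F)(F)F
Why: Enol triflate formation: the non-chelated tetramethylammonium enolate is sulfonylated on oxygen in its extended geometry, which puts the triflate trans to the ester (E).

Step 3
Reactants: 4
Product: 5 methyl (2E,6E,10E)-3-(hydroxymethyl)-7,11,15-trimethylhexadeca-2,6,10,14-tetraenoate
Conditions: Bu3SnCH2OH, Pd(PPh3)4 (5 mol %), LiCl, 1,4-dioxane, 90 °C
Reagents that add atoms: (tributylstannyl)methanol, CCCC[Sn](CCCC)(CCCC)CO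
Why: Stille coupling of the β-triflyloxy enoate with the α-oxygenated stannane transfers CH2OH with retention of the alkene geometry, and the trans relation of CH2OH and ester excludes lactonisation.

Step 4
Reactants: 5
Product: 6 methyl (2E,6E,10E)-3-[(TBSO)methyl]-7,11,15-trimethylhexadeca-2,6,10,14-tetraenoate
Conditions: TBSCl, imidazole, DMF, rt
Reagents that add atoms: tert-butyldimethylsilyl chloride, CC(C)(C)[Si](C)(C)Cl
Why: Silyl ether formation masks the primary alcohol for the reduction and for the boron-mediated rearrangement.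

Step 5
Reactants: 6
Product: 7 (2E,6E,10E)-3-[(TBSO)methyl]-7,11,15-trimethylhexadeca-2,6,10,14-tetraen-1-ol (CH2OTBS trans to CH2OH)
Conditions: i-Bu2AlH (DIBAL-H, 2.2 equiv), CH2Cl2, −78 °C; Rochelle salt
Reagents that add atoms: none
Why: 1,2-Reduction of the conjugated ester by the aluminium hydride gives the allylic alcohol and leaves the alkenes and the silyl ether untouched.

Step 6
Reactants: 7; 8 5-(tert-butyldimethylsilyloxy)pentanoic acid
Product: 9 (2E,6E,10E)-3-[(TBSO)methyl]-7,11,15-trimethylhexadeca-2,6,10,14-tetraen-1-yl 5-(TBSO)pentanoate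
Conditions: DCC, DMAP (cat.), CH2Cl2, 0 °C → rt
Reagents that add atoms: none
Why: Steglich esterification joins the two fragments under neutral conditions.

Step 7
Reactants: 9
Product: 12 (2R,3R)-2-[3-(TBSO)propyl]-3-[(TBSO)methyl]-3-homofarnesylpent-4-enoic acid, via boron ketene acetal 10 (not isolated), via acyloxyborane 11 (not isolated)
Conditions: (4S,5S)-2-bromo-1,3-bis[3,5-bis(trifluoromethyl)phenylsulfonyl]-4,5-diphenyl-1,3,2-diazaborolidine (1.3 equiv, made from the (S,S)-bis-sulfonamide and BBr3 in CH2Cl2), Et3N, toluene/hexane, −78 °C, then −20 → 4 °C; aqueous work-up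
Reagents that add atoms: none
Why: Ireland–Claisen rearrangement of a chiral boron ketene acetal: the E(O)-enolate (side chain cis to the allyloxy oxygen) and the (2E)-allyl unit pass through a chair with CH2OTBS equatorial and the homofarnesyl chain axial at the forming quaternary carbon, which sets the relative configuration of C1 and C2, and the (S,S)-diazaborolidine differentiates the two mirror-image chairs.

Step 8
Reactants: 12
Product: 14 methyl (4R,5R)-4-[3-(TBSO)propyl]-5-[(TBSO)methyl]-5-homofarnesyl-2-methyl-3-oxohept-6-enoate (both C2 epimers), via acyl imidazole 13 (not isolated)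
Conditions: CDI, THF, rt; then potassium methyl 2-methylmalonate, MgCl2, Et3N, MeCN, rt → 45 °C; aq. citric acid
Reagents that add atoms: potassium methyl 2-methylmalonate, COC(=O)C(C)C(=O)[O-].[K+]
Why: C-Acylation of the magnesium enolate of the malonate half ester by the acyl imidazole, then decarboxylation (decarboxylative Claisen condensation), gives the β-keto ester under near-neutral conditions that do not epimerise C2; the new α-centre is a mixture that step 9 removes.

Step 9
Reactants: 14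
Product: 15 methyl (2E,4R,5R)-4-[3-(TBSO)propyl]-5-[(TBSO)methyl]-5-homofarnesyl-2-methyl-3-(tosyloxy)hepta-2,6-dienoate (tosylate trans to the ester)
Conditions: TsCl, N-methylimidazole, Et3N, MeCN, −15 → 0 °C
Reagents that add atoms: p-toluenesulfonyl chloride, Cc1ccc(cc1)S(Cl)(=O)=O
Why: O-Sulfonylation of the non-chelated ammonium enolate of the α-methyl β-keto ester gives the (E)-enol tosylate, which fixes the geometry of the later tetrasubstituted alkene.

Step 10
Reactants: 15
Product: 16 methyl (2E,4R,5R)-4-[3-(TBSO)propyl]-5-[(TBSO)methyl]-5-homofarnesyl-2-methyl-6-oxo-3-(tosyloxy)hept-2-enoate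
Conditions: PdCl2 (10 mol %), CuCl (1 equiv), O2 (1 atm), DMF/H2O 7:1, rt
Reagents that add atoms: water, O
Why: Wacker oxidation: Markovnikov hydroxypalladation of the only monosubstituted alkene gives the methyl ketone, while the trisubstituted alkenes and the enol tosylate do not react.

Step 11
Reactants: 16
Product: 17 methyl (2Z,4S,5R)-3-ethenyl-4-[3-(TBSO)propyl]-5-[(TBSO)methyl]-5-homofarnesyl-2-methyl-6-oxohept-2-enoate
Conditions: vinylboronic acid pinacol ester, Pd(OAc)2 (5 mol %), SPhos, K3PO4, THF/H2O, 60 °C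
Reagents that add atoms: vinylboronic acid pinacol ester, C=CB1OC(C)(C)C(C)(C)O1
Why: Suzuki–Miyaura coupling of the enol tosylate proceeds with retention and gives the dienoate with the vinyl group cis to the methyl group and C2 cis to the ester.

Step 12
Reactants: 17
Product: 19 methyl (2Z,4S,5R)-3-(2-hydroxyethyl)-4-[3-(TBSO)propyl]-5-[(TBSO)methyl]-5-homofarnesyl-2-methyl-6-oxohept-2-enoate, via alkylborane 18 (not isolated)
Conditions: 9-BBN (1.2 equiv), THF, 0 °C → rt; then H2O2, pH 7 phosphate buffer, 0 °C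
Reagents that add atoms: hydrogen peroxide, OO
Why: Hydroboration–oxidation: 9-BBN adds to the monosubstituted diene terminus with boron on the end carbon, faster than it attacks the hindered ketone, the tetrasubstituted enoate or the trisubstituted alkenes.

Step 13
Reactants: 19
Product: 20 methyl (2Z,4S,5R)-3-(2-iodoethyl)-4-[3-(TBSO)propyl]-5-[(TBSO)methyl]-5-homofarnesyl-2-methyl-6-oxohept-2-enoate
Conditions: I2, PPh3, imidazole, CH2Cl2, 0 °C
Reagents that add atoms: iodine, II
Why: Appel iodination converts the primary alcohol into the iodide by SN2 displacement of the oxyphosphonium ion.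

Step 14
Reactants: 20
Product: 22 methyl (2Z)-2-[(2S,3R,4R)-4-hydroxy-4-methyl-2-[3-(TBSO)propyl]-3-[(TBSO)methyl]-3-homofarnesylcyclohexylidene]propanoate, via alkylsamarium 21 (not isolated)
Conditions: SmI2 (2.5 equiv), NiI2 (2 mol %), THF, −20 → 0 °C; sat. aq. NH4Cl
Reagents that add atoms: none
Why: Two single-electron transfers from SmI2, speeded by NiI2, turn the primary C5–I bond into an alkylsamarium (trivalent samarium) that adds to the C6 methyl ketone, and work-up protonates the samarium alkoxide. The closest known reaction type is the samarium Barbier cyclisation of ω-iodoalkyl ketones to cycloalkanols. The ring closes in the 6-exo-trig mode, C5 attacking the C6 carbonyl carbon, and this forms the cyclohexane. The new stereocentre C6 is controlled by C2 and C1 through a chair: allylic strain with the ester on Cα, cis to C2, forces the C2 side chain axial, the ketone methyl takes the equatorial site to avoid a syn-diaxial clash with that chain, and the oxygen therefore ends up axial, cis to the CH2OTBS group on C1 and to the C2 chain (R at C6). The step needs reduction of the C–I bond before ketone or enoate and no attack on the ester; the ester lies trans to the C4–C5 arm across the alkene and cannot be reached, the tetrasubstituted enoate is slow to accept electrons, and the only radical ring closure open to the homoallylic radical (3-exo) is reversible.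

Step 15
Reactants: 22
Product: 23 (2Z)-2-[(2S,3R,4R)-4-hydroxy-4-methyl-2-[3-(TBSO)propyl]-3-[(TBSO)methyl]-3-homofarnesylcyclohexylidene]propan-1-ol
Conditions: i-Bu2AlH (DIBAL-H, 4 equiv), CH2Cl2, −78 → −20 °C; Rochelle salt
Reagents that add atoms: none
Why: 1,2-Reduction of the hindered enoate, the only carbonyl group left, gives the allylic alcohol.

Step 16
Reactants: 23
Product: 24 (2Z)-2-[(2S,3R,4R)-4-hydroxy-4-methyl-2-[3-(TBSO)propyl]-3-[(TBSO)methyl]-3-homofarnesylcyclohexylidene]propanal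
Conditions: MnO2 (activated, excess), CH2Cl2, rt
Reagents that add atoms: none
Why: MnO2 oxidises the allylic primary alcohol, the only oxidisable hydroxyl, to the enal without moving the tetrasubstituted alkene.

Step 17
Reactants: 24
Product: 25 (2Z)-2-[(2S,3R,4R)-4-hydroxy-3-(hydroxymethyl)-2-(3-hydroxypropyl)-4-methyl-3-homofarnesylcyclohexylidene]propanal (the target)
Conditions: HF·pyridine, pyridine, THF, 0 °C → rt
Reagents that add atoms: none
Why: Buffered fluoride cleaves both primary silyl ethers and should leave the tertiary alcohol and the (Z)-enal intact.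

Compound list

1 | methyl acetoacetate | CC(=O)CC(=O)OC | starting material
2 | (2E,6E)-farnesyl bromide | CC(C)=CCC/C(C)=C/CC/C(C)=C/CBr | starting material
3 | methyl (6E,10E)-7,11,15-trimethyl-3-oxohexadeca-6,10,14-trienoate | CC(C)=CCC/C(C)=C/CC/C(C)=C/CCC(=O)CC(=O)OC | intermediate
4 | (2E)-enol triflate of 3 | CC(C)=CCC/C(C)=C/CC/C(C)=C/CC/C(OS(=O)(=O)C(F)(F)F)=C\C(=O)OC | intermediate
5 | methyl (2E,6E,10E)-3-(hydroxymethyl)-7,11,15-trimethylhexadeca-2,6,10,14-tetraenoate | CC(C)=CCC/C(C)=C/CC/C(C)=C/CC/C(CO)=C\C(=O)OC | intermediate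
6 | TBS ether of 5 | CC(C)=CCC/C(C)=C/CC/C(C)=C/CC/C(CO[Si](C)(C)C(C)(C)C)=C\C(=O)OC | intermediate
7 | (2E,6E,10E)-3-[(TBSO)methyl]-7,11,15-trimethylhexadeca-2,6,10,14-tetraen-1-ol | CC(C)=CCC/C(C)=C/CC/C(C)=C/CC/C(CO[Si](C)(C)C(C)(C)C)=C\CO | intermediate
8 | 5-(tert-butyldimethylsilyloxy)pentanoic acid | CC(C)(C)[Si](C)(C)OCCCCC(=O)O | starting material
9 | ester of 7 with 8 | CC(C)=CCC/C(C)=C/CC/C(C)=C/CC/C(CO[Si](C)(C)C(C)(C)C)=C\COC(=O)CCCCO[Si](C)(C)C(C)(C)C | intermediate
10 | E(O)-boron ketene acetal of 9 on the (4S,5S)-diazaborolidine | CC(C)=CCC/C(C)=C/CC/C(C)=C/CC/C(CO[Si](C)(C)C(C)(C)C)=C\CO/C(OB1N(S(=O)(=O)c2cc(cc(c2)C(F)(F)F)C(F)(F)F)[C@@H](c2ccccc2)[C@H](c2ccccc2)N1S(=O)(=O)c1cc(cc(c1)C(F)(F)F)C(F)(F)F)=C\CCCO[Si](C)(C)C(C)(C)C | intermediate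
11 | acyloxyborane of acid 12 | CC(C)=CCC/C(C)=C/CC/C(C)=C/CC[C@](C=C)(CO[Si](C)(C)C(C)(C)C)[C@@H](CCCO[Si](C)(C)C(C)(C)C)C(=O)OB1N(S(=O)(=O)c2cc(cc(c2)C(F)(F)F)C(F)(F)F)[C@@H](c2ccccc2)[C@H](c2ccccc2)N1S(=O)(=O)c1cc(cc(c1)C(F)(F)F)C(F)(F)F | intermediate
12 | (2R,3R)-2-[3-(TBSO)propyl]-3-[(TBSO)methyl]-3-homofarnesylpent-4-enoic acid | CC(C)=CCC/C(C)=C/CC/C(C)=C/CC[C@](C=C)(CO[Si](C)(C)C(C)(C)C)[C@@H](CCCO[Si](C)(C)C(C)(C)C)C(=O)O | intermediate
13 | acyl imidazole of 12 | CC(C)=CCC/C(C)=C/CC/C(C)=C/CC[C@](C=C)(CO[Si](C)(C)C(C)(C)C)[C@@H](CCCO[Si](C)(C)C(C)(C)C)C(=O)n1ccnc1 | intermediate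
14 | methyl (4R,5R)-4-[3-(TBSO)propyl]-5-[(TBSO)methyl]-5-homofarnesyl-2-methyl-3-oxohept-6-enoate (C2 epimers) | CC(C)=CCC/C(C)=C/CC/C(C)=C/CC[C@](C=C)(CO[Si](C)(C)C(C)(C)C)[C@@H](CCCO[Si](C)(C)C(C)(C)C)C(=O)C(C)C(=O)OC | intermediate
15 | (2E)-enol tosylate of 14 | CC(C)=CCC/C(C)=C/CC/C(C)=C/CC[C@](C=C)(CO[Si](C)(C)C(C)(C)C)[C@@H](CCCO[Si](C)(C)C(C)(C)C)/C(=C(/C)C(=O)OC)OS(=O)(=O)c1ccc(C)cc1 | intermediate
16 | methyl ketone from 15 (6-oxo enol tosylate) | CC(C)=CCC/C(C)=C/CC/C(C)=C/CC[C@](C(C)=O)(CO[Si](C)(C)C(C)(C)C)[C@@H](CCCO[Si](C)(C)C(C)(C)C)/C(=C(/C)C(=O)OC)OS(=O)(=O)c1ccc(C)cc1 | intermediate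
17 | methyl (2Z,4S,5R)-3-ethenyl-4-[3-(TBSO)propyl]-5-[(TBSO)methyl]-5-homofarnesyl-2-methyl-6-oxohept-2-enoate | CC(C)=CCC/C(C)=C/CC/C(C)=C/CC[C@](C(C)=O)(CO[Si](C)(C)C(C)(C)C)[C@@H](CCCO[Si](C)(C)C(C)(C)C)/C(=C(/C)C(=O)OC)C=C | intermediate
18 | B-alkyl-9-borabicyclo[3.3.1]nonane from 17 (boron on C5) | CC(C)=CCC/C(C)=C/CC/C(C)=C/CC[C@](C(C)=O)(CO[Si](C)(C)C(C)(C)C)[C@@H](CCCO[Si](C)(C)C(C)(C)C)/C(=C(/C)C(=O)OC)CCB1C2CCCC1CCC2 | intermediate
19 | 3-(2-hydroxyethyl) analogue of 17 | CC(C)=CCC/C(C)=C/CC/C(C)=C/CC[C@](C(C)=O)(CO[Si](C)(C)C(C)(C)C)[C@@H](CCCO[Si](C)(C)C(C)(C)C)/C(=C(/C)C(=O)OC)CCO | intermediate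
20 | 3-(2-iodoethyl) analogue of 17 (iodo ketone) | CC(C)=CCC/C(C)=C/CC/C(C)=C/CC[C@](C(C)=O)(CO[Si](C)(C)C(C)(C)C)[C@@H](CCCO[Si](C)(C)C(C)(C)C)/C(=C(/C)C(=O)OC)CCI | intermediate
21 | alkylsamarium diiodide from 20 | CC(C)=CCC/C(C)=C/CC/C(C)=C/CC[C@](C(C)=O)(CO[Si](C)(C)C(C)(C)C)[C@@H](CCCO[Si](C)(C)C(C)(C)C)/C(=C(/C)C(=O)OC)CC[Sm](I)I | intermediate
22 | methyl (2Z)-2-[(2S,3R,4R)-4-hydroxy-4-methyl-2-[3-(TBSO)propyl]-3-[(TBSO)methyl]-3-homofarnesylcyclohexylidene]propanoate | CC(C)=CCC/C(C)=C/CC/C(C)=C/CC[C@]1(CO[Si](C)(C)C(C)(C)C)[C@@H](CCCO[Si](C)(C)C(C)(C)C)/C(=C(/C)C(=O)OC)CC[C@@]1(C)O | intermediate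
23 | allylic alcohol from 22 | CC(C)=CCC/C(C)=C/CC/C(C)=C/CC[C@]1(CO[Si](C)(C)C(C)(C)C)[C@@H](CCCO[Si](C)(C)C(C)(C)C)/C(=C(/C)CO)CC[C@@]1(C)O | intermediate
24 | bis-TBS ether of the target enal | CC(C)=CCC/C(C)=C/CC/C(C)=C/CC[C@]1(CO[Si](C)(C)C(C)(C)C)[C@@H](CCCO[Si](C)(C)C(C)(C)C)/C(=C(/C)C=O)CC[C@@]1(C)O | intermediate
25 | (2Z)-2-[(2S,3R,4R)-4-hydroxy-3-(hydroxymethyl)-2-(3-hydroxypropyl)-4-methyl-3-homofarnesylcyclohexylidene]propanal | CC(C)=CCC/C(C)=C/CC/C(C)=C/CC[C@]1(CO)[C@@H](CCCO)/C(=C(/C)C=O)CC[C@@]1(C)O | target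

Total step count: 17. Longest linear sequence: 17 steps (1 and 2 to 25); acid 8 enters in step 6.

Steps most likely to fail

1. Step 14 (key step). The primary radical or alkylsamarium may be diverted before it reaches the hindered ketone, by protonation to the deiodinated chain or by 3-exo addition to the enoate followed by reduction. The chair may also fail to separate the two ketone faces well enough. The fallback forms the same C5–C6 bond by ketyl–carbonyl coupling and sets out from alcohol 19. Dess–Martin periodinane should give keto aldehyde F1. SmI2 with t-BuOH in THF at −78 °C should then close the ring by pinacol coupling to cis-diol F2, in which the ketone methyl is again expected equatorial. PhOC(S)Cl and pyridine should acylate only the secondary hydroxyl to give thionocarbonate F3. Barton–McCombie deoxygenation (Bu3SnH, AIBN, toluene, 80 °C) should remove that oxygen and come back to the route at 22.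

2. Step 7. Rearrangement at the fully substituted allyl terminus is slow, so the boron enolate may lose its geometry, or the controller may not differentiate the two chairs (or may favour the wrong one). The fallback gives up reagent control and sets out from ester 9. LiN(i-Pr)2 and Me3SiCl in THF (−78 °C → rt) should give silyl ketene acetal F4, which rearranges through the same chair. Aqueous work-up should give acid 12 together with its mirror image F5, with the same relative configuration. Crystallisation with one enantiomer of 1-phenylethylamine, selected to precipitate the (2R,3R)-acid, should give the salt F6 of 12 and leave F5 in the mother liquor. Acidification of F6 comes back to the route at 12.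

3. Step 9. Enolisation of the hindered α-methyl β-keto ester may not give a single enolate geometry, which would erode the E/Z ratio of the tosylate and so the alkene geometry of the target. The fallback builds the alkene by syn-carbometalation of an alkyne and sets out from acid 12 (through acyl imidazole 13). Potassium methyl malonate, MgCl2 and Et3N should give β-keto ester F7. Tf2O with excess LiN(SiMe3)2 should dehydrate it in one flask to ynoate F8. Wacker oxidation (PdCl2, CuCl, O2) should give keto ynoate F9. Syn-carbocupration (CH2=CHMgBr, CuI, THF, −78 °C) with an iodine quench should give α-iodo dienoate F10, vinyl cis to iodine. Negishi coupling (MeZnCl, Pd(PPh3)4) with retention comes back to the route at 17.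

Further compounds

F1 | step 14 | keto aldehyde, 3-(2-oxoethyl) analogue of 17 | CC(C)=CCC/C(C)=C/CC/C(C)=C/CC[C@](C(C)=O)(CO[Si](C)(C)C(C)(C)C)[C@@H](CCCO[Si](C)(C)C(C)(C)C)/C(=C(/C)C(=O)OC)CC=O
F2 | step 14 | cis-diol, 22 with an extra hydroxyl on C5 cis to the C6 hydroxyl | CC(C)=CCC/C(C)=C/CC/C(C)=C/CC[C@]1(CO[Si](C)(C)C(C)(C)C)[C@@H](CCCO[Si](C)(C)C(C)(C)C)/C(=C(/C)C(=O)OC)C[C@@H](O)[C@@]1(C)O
F3 | step 14 | O-phenyl thionocarbonate of the C5 hydroxyl of F2 | CC(C)=CCC/C(C)=C/CC/C(C)=C/CC[C@]1(CO[Si](C)(C)C(C)(C)C)[C@@H](CCCO[Si](C)(C)C(C)(C)C)/C(=C(/C)C(=O)OC)C[C@@H](OC(=S)Oc2ccccc2)[C@@]1(C)O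
F4 | step 7 | trimethylsilyl ketene acetal of 9 (side chain cis to the allyloxy group) | CC(C)=CCC/C(C)=C/CC/C(C)=C/CC/C(CO[Si](C)(C)C(C)(C)C)=C\CO/C(O[Si](C)(C)C)=C\CCCO[Si](C)(C)C(C)(C)C
F5 | step 7 | (2S,3S)-enantiomer of acid 12 | CC(C)=CCC/C(C)=C/CC/C(C)=C/CC[C@@](C=C)(CO[Si](C)(C)C(C)(C)C)[C@H](CCCO[Si](C)(C)C(C)(C)C)C(=O)O
F6 | step 7 | 1-phenylethylammonium salt of acid 12 (the structure does not show the hand of the amine) | CC(C)=CCC/C(C)=C/CC/C(C)=C/CC[C@](C=C)(CO[Si](C)(C)C(C)(C)C)[C@@H](CCCO[Si](C)(C)C(C)(C)C)C(=O)[O-].CC([NH3+])c1ccccc1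
F7 | step 9 | β-keto ester without the 2-methyl group (from 12 and methyl malonate) | CC(C)=CCC/C(C)=C/CC/C(C)=C/CC[C@](C=C)(CO[Si](C)(C)C(C)(C)C)[C@@H](CCCO[Si](C)(C)C(C)(C)C)C(=O)CC(=O)OC
F8 | step 9 | ynoate, methyl hept-6-en-2-ynoate with the substituents of 12 at C4 and C5 | CC(C)=CCC/C(C)=C/CC/C(C)=C/CC[C@](C=C)(CO[Si](C)(C)C(C)(C)C)[C@@H](CCCO[Si](C)(C)C(C)(C)C)C#CC(=O)OC
F9 | step 9 | keto ynoate, methyl 6-oxohept-2-ynoate with the same substituents | CC(C)=CCC/C(C)=C/CC/C(C)=C/CC[C@](C(C)=O)(CO[Si](C)(C)C(C)(C)C)[C@@H](CCCO[Si](C)(C)C(C)(C)C)C#CC(=O)OC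
F10 | step 9 | α-iodo dienoate, 17 with iodine in place of the 2-methyl group (iodine cis to vinyl) | CC(C)=CCC/C(C)=C/CC/C(C)=C/CC[C@](C(C)=O)(CO[Si](C)(C)C(C)(C)C)[C@@H](CCCO[Si](C)(C)C(C)(C)C)/C(=C(/I)C(=O)OC)C=C
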